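**Retrosynthetic overview**

1. The formyl group on ring C is carried as an aryl bromide (Br–Li exchange/DMF at the end), and all hydroxyls are released last from silyl ethers.
2. The arylglycerol chain (C7′ benzylic to ring A, C8′, C9′) comes from an Evans syn aldol between the ring B aryloxyacetyl imide and O-silylated vanillin, followed by Mitsunobu inversion at C7′ to the erythro (7′S,8′R) array.
3. The strategy rests on one feature of ring D (O1, C2, C3, fused to ring C): C2 carries ring B and makes both new ring bonds, C2–C3 and O1–C2. C2 is therefore delivered as a one-carbon ring B benzylidene, a chiral sulfonium ylide, to an ortho-quinone methide built from ring C and C3 (with its C9 arm).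
4. Ring D is the only ring formed; rings A, B and C are bought (vanillin, syringaldehyde, 5-bromo-2-hydroxy-3-methoxybenzaldehyde), and the chiral thiolane comes from (2S,5S)-hexane-2,5-diol.

Key step: step 11

Shorthand: DHB = (2R,3S)-5-bromo-3-[(tert-butyldiphenylsilyl)oxymethyl]-7-methoxy-2,3-dihydro-1-benzofuran-2-yl.

Remark (assumption): the thiolanium benzylide is taken to react through the same ylide face as in its aldehyde epoxidations, which for the (2R,5R)-thiolane corresponds to 2R after the inverting ring closure. If the annulation should give the (2S,3R) series, the enantiomeric thiolane from (2R,5R)-hexane-2,5-diol is used in the same steps.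

**Route**

Step 1
Reactants: 1 5-bromo-2-hydroxy-3-methoxybenzaldehyde
Product: 2 4-bromo-2-ethenyl-6-methoxyphenol
Conditions: Ph3PCH3Br (2.5 equiv), KOtBu (2.5 equiv), THF, 0 °C → rt
Reagents that add atoms: methyltriphenylphosphonium bromide, C[P+](c1ccccc1)(c1ccccc1)c1ccccc1.[Br-]
Why: Wittig methylenation, in which excess ylide first deprotonates the phenol and then olefinates the salicylaldehyde, is a standard entry to 2-vinylphenols.

Step 2
Reactants: 2 4-bromo-2-ethenyl-6-methoxyphenol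
Product: 3 rac-1-(5-bromo-2-hydroxy-3-methoxyphenyl)ethane-1,2-diol
Conditions: K2OsO4·2H2O (2 mol %), NMO (1.5 equiv), acetone/H2O, rt
Reagents that add atoms: N-methylmorpholine N-oxide, C[N+]1([O-])CCOCC1; water, O
Why: Upjohn syn-dihydroxylation of the styrene double bond should give the diol, and the racemic benzylic stereocenter is harmless because this carbon becomes trigonal in step 11.

Step 3
Reactants: 3 rac-1-(5-bromo-2-hydroxy-3-methoxyphenyl)ethane-1,2-diol
Product: 4 rac-4-bromo-2-[2-(tert-butyldiphenylsilyloxy)-1-hydroxyethyl]-6-methoxyphenol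
Conditions: TBDPSCl (1.05 equiv), imidazole, CH2Cl2, 0 °C
Reagents that add atoms: tert-butyl(chloro)diphenylsilane, CC(C)(C)[Si](Cl)(c1ccccc1)c1ccccc1
Why: Silylation with the bulky chlorosilane under imidazole catalysis should select the primary hydroxyl over the secondary benzylic hydroxyl and the doubly ortho-substituted, hydrogen-bonded phenol.

Step 4
Reactants: 4 rac-4-bromo-2-[2-(tert-butyldiphenylsilyloxy)-1-hydroxyethyl]-6-methoxyphenol
Product: 5 rac-4-bromo-2-[2-(tert-butyldiphenylsilyloxy)-1-(4-methylbenzenesulfonyl)ethyl]-6-methoxyphenol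
Conditions: p-TolSO2H (2 equiv), CH2Cl2, rt
Reagents that add atoms: 4-methylbenzenesulfinic acid, Cc1ccc(cc1)S(=O)O
Why: Acid-promoted SN1-type substitution of an ortho-hydroxybenzylic alcohol by a sulfinic acid (S-alkylation) is the usual way to 2-(1-sulfonylalkyl)phenols, and the TBDPS ether should withstand the weak acid; the sulfone-bearing stereocenter is racemic and is erased in step 11.

Step 5
Reactants: 6 syringaldehyde
Product: 7 ethyl 2-(4-formyl-2,6-dimethoxyphenoxy)acetate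
Conditions: BrCH2CO2Et, K2CO3, DMF, rt
Reagents that add atoms: ethyl bromoacetate, CCOC(=O)CBr
Why: Williamson etherification of the acidic phenol installs an ester arm that protects the ring B oxygen through the key step and later supplies C8′ and C9′.

Step 6
Reactants: 7 ethyl 2-(4-formyl-2,6-dimethoxyphenoxy)acetate
Product: 8 ethyl 2-[4-(hydroxymethyl)-2,6-dimethoxyphenoxy]acetate
Conditions: NaBH4 (0.5 equiv), EtOH/THF, 0 °C
Reagents that add atoms: none
Why: Borohydride reduction of the aldehyde at 0 °C is much faster than attack on the ethyl ester, so chemoselective formation of the benzylic alcohol is expected.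

Step 7
Reactants: 8 ethyl 2-[4-(hydroxymethyl)-2,6-dimethoxyphenoxy]acetate
Product: 9 ethyl 2-[4-(bromomethyl)-2,6-dimethoxyphenoxy]acetate
Conditions: PBr3 (0.4 equiv), CH2Cl2, 0 °C
Reagents that add atoms: phosphorus tribromide, BrP(Br)Br
Why: Bromination of a primary benzylic alcohol through its phosphite ester (SN2 by bromide) is routine for 3,4,5-trialkoxybenzyl alcohols and leaves the ester untouched.

Step 8
Reactants: 10 (2S,5S)-hexane-2,5-diol
Product: 11 (2S,5S)-hexane-2,5-diyl dimethanesulfonate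
Conditions: MsCl, Et3N, CH2Cl2, 0 °C
Reagents that add atoms: methanesulfonyl chloride, CS(=O)(=O)Cl
Why: O-Sulfonylation activates both secondary alcohols without touching the C–O bonds, so both stereocenters are retained.

Step 9
Reactants: 11 (2S,5S)-hexane-2,5-diyl dimethanesulfonate
Product: 12 (2R,5R)-2,5-dimethylthiolane
Conditions: Na2S·9H2O, DMSO, rt
Reagents that add atoms: sodium sulfide, [Na+].[Na+].[S-2]
Why: Double SN2 displacement by sulfide (inter- then intramolecular, 5-exo-tet) inverts both carbons and so should turn the (2S,5S)-dimesylate into the (2R,5R)-thiolane.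

Step 10
Reactants: 9 ethyl 2-[4-(bromomethyl)-2,6-dimethoxyphenoxy]acetate; 12 (2R,5R)-2,5-dimethylthiolane
Product: 13 (2R,5R)-1-[4-(2-ethoxy-2-oxoethoxy)-3,5-dimethoxybenzyl]-2,5-dimethylthiolan-1-ium tetrafluoroborate
Conditions: AgBF4 (1.0 equiv), CH2Cl2, 0 °C → rt, dark
Reagents that add atoms: silver tetrafluoroborate, [Ag+].F[B-](F)(F)F
Why: S-Alkylation of the hindered sulfide by the benzylic bromide is driven by precipitation of AgBr, and because the thiolane is C2-symmetric the sulfonium centre is not stereogenic, so a single salt should result.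

Step 11
Reactants: 5 rac-4-bromo-2-[2-(tert-butyldiphenylsilyloxy)-1-(4-methylbenzenesulfonyl)ethyl]-6-methoxyphenol; 13 (2R,5R)-1-[4-(2-ethoxy-2-oxoethoxy)-3,5-dimethoxybenzyl]-2,5-dimethylthiolan-1-ium tetrafluoroborate
Product: 17 ethyl 2-(4-DHB-2,6-dimethoxyphenoxy)acetate, via thiolanium benzylide 14 (not isolated), via ortho-quinone methide 15 (not isolated), via sulfonium phenoxide betaine 16 (not isolated)
Conditions: Cs2CO3 (4 equiv), 13 (1.5 equiv), CH2Cl2/MeCN, −30 °C, slow addition of 5, then → 0 °C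
Reagents that add atoms: none
Why: Proposed new method: Cs2CO3 turns phenol 5 into its phenoxide, which expels toluenesulfinate by 1,4-elimination to give quinone methide 15, and deprotonates salt 13 at the benzylic carbon to give ylide 14; the ylide carbon adds to the exocyclic carbon of 15 (C2–C3, driven by rearomatisation of ring C) to give betaine 16, whose phenoxide displaces the thiolane at C2 with inversion (O1–C2). The closest known reaction types are the carbonate-mediated [4+1] annulation of carbonyl-stabilised sulfonium ylides with quinone methides released from 2-(1-tosylalkyl)phenols, which gives trans-2,3-dihydrobenzofurans, and the asymmetric epoxidation of aldehydes with this C2-symmetric thiolanium benzylide; the combination of a semi-stabilised chiral benzylide with an alkyl-substituted quinone methide is the untested part. Ring D closes by a 5-exo-tet SN2 displacement. C2 is controlled by the thiolane: sulfur is not stereogenic, so one ylide is present, a ring methyl shields one face of the ylide carbon, and addition through the open face followed by inversion should give 2R; C3 is set in the same C–C bond formation, in which ring B and the silyloxymethyl group stay apart on the way to the anti betaine, so that the ring closes trans (3S). The step needs enantioselectivity, trans diastereoselectivity and capture of 15 before it tautomerises to a vinylphenol or the phenoxide is benzylated by 13; these are secured by the chiral sulfide, by the electron-rich ring B that makes C2 a good electrophile for fast closure, and by adding 5 slowly to an excess of the ylide at low temperature.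

Step 12
Reactants: 17 ethyl 2-(4-DHB-2,6-dimethoxyphenoxy)acetate
Product: 18 2-(4-DHB-2,6-dimethoxyphenoxy)acetic acid
Conditions: LiOH·H2O, THF/H2O, 0 °C → rt; then 1 M HCl to pH 3
Reagents that add atoms: lithium hydroxide, [Li+].[OH-]
Why: Saponification of the unhindered ethyl ester needs only mild hydroxide, under which the TBDPS ether, the aryl bromide and the non-enolisable stereocenters C2 and C3 should be stable.

Step 13
Reactants: 18 2-(4-DHB-2,6-dimethoxyphenoxy)acetic acid; 19 (S)-4-benzyl-1,3-oxazolidin-2-one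
Product: 21 (4S)-4-benzyl-3-[2-(4-DHB-2,6-dimethoxyphenoxy)acetyl]-1,3-oxazolidin-2-one, via mixed pivalic anhydride 20 (not isolated)
Conditions: PivCl, Et3N, THF, −20 °C; then 19, LiCl, −20 °C → rt
Reagents that add atoms: none
Why: N-Acylation of the oxazolidinone by the mixed pivalic anhydride under LiCl/Et3N activation avoids strong base, so the aryl bromide and the silyl ether are not at risk.

Step 14
Reactants: 22 vanillin
Product: 23 3-methoxy-4-(triisopropylsilyloxy)benzaldehyde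
Conditions: TIPSCl, imidazole, DMF, rt
Reagents that add atoms: chlorotriisopropylsilane, CC(C)[Si](Cl)(C(C)C)C(C)C
Why: Phenol silylation with TIPSCl/imidazole gives an aryl silyl ether robust enough for the aldol, hydride, methanolysis and organolithium steps that follow.

Step 15
Reactants: 21 (4S)-4-benzyl-3-[2-(4-DHB-2,6-dimethoxyphenoxy)acetyl]-1,3-oxazolidin-2-one; 23 3-methoxy-4-(triisopropylsilyloxy)benzaldehyde
Product: 25 (4S)-4-benzyl-3-{(2S,3R)-2-(4-DHB-2,6-dimethoxyphenoxy)-3-hydroxy-3-[3-methoxy-4-(triisopropylsilyloxy)phenyl]propanoyl}-1,3-oxazolidin-2-one, via dibutylboron Z-enolate 24 (not isolated)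
Conditions: Bu2BOTf, iPr2NEt, CH2Cl2, −78 → 0 °C; 23, −78 → 0 °C; pH 7 buffer, MeOH, H2O2, 0 °C
Reagents that add atoms: none
Why: Evans syn aldol reaction of an aryloxyacetyl imide: the Z boron enolate reacts through a Zimmerman–Traxler chair on the face opposite the benzyl group of the (S)-auxiliary, which should set C8′ as R (final) and C7′ as R (inverted in step 18).

Step 16
Reactants: 25 (4S)-4-benzyl-3-{(2S,3R)-2-(4-DHB-2,6-dimethoxyphenoxy)-3-hydroxy-3-[3-methoxy-4-(triisopropylsilyloxy)phenyl]propanoyl}-1,3-oxazolidin-2-one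
Product: 26 (1R,2R)-2-(4-DHB-2,6-dimethoxyphenoxy)-1-[3-methoxy-4-(triisopropylsilyloxy)phenyl]propane-1,3-diol
Conditions: LiBH4 (2 equiv), H2O (1 equiv), Et2O/THF, 0 °C
Reagents that add atoms: none
Why: Reductive cleavage of the N-acyl oxazolidinone with LiBH4 gives the primary alcohol (C9′) and releases the auxiliary without touching the stereocenters, the silyl ethers or the aryl bromide.

Step 17
Reactants: 26 (1R,2R)-2-(4-DHB-2,6-dimethoxyphenoxy)-1-[3-methoxy-4-(triisopropylsilyloxy)phenyl]propane-1,3-diol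
Product: 27 (1R,2R)-3-(tert-butyldimethylsilyloxy)-2-(4-DHB-2,6-dimethoxyphenoxy)-1-[3-methoxy-4-(triisopropylsilyloxy)phenyl]propan-1-ol
Conditions: TBSCl (1.1 equiv), imidazole, CH2Cl2, 0 °C
Reagents that add atoms: tert-butyl(chloro)dimethylsilane, CC(C)(C)[Si](C)(C)Cl
Why: Silylation of a 1,3-diol with TBSCl/imidazole at 0 °C is selective for the primary hydroxyl over the hindered secondary benzylic one.

Step 18
Reactants: 27 (1R,2R)-3-(tert-butyldimethylsilyloxy)-2-(4-DHB-2,6-dimethoxyphenoxy)-1-[3-methoxy-4-(triisopropylsilyloxy)phenyl]propan-1-ol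
Product: 28 (1S,2R)-3-(tert-butyldimethylsilyloxy)-2-(4-DHB-2,6-dimethoxyphenoxy)-1-[3-methoxy-4-(triisopropylsilyloxy)phenyl]propyl 4-nitrobenzoate
Conditions: 4-O2NC6H4CO2H, PPh3, DIAD, THF, 0 °C → rt
Reagents that add atoms: 4-nitrobenzoic acid, OC(=O)c1ccc(cc1)[N+](=O)[O-]
Why: Mitsunobu inversion, in which the carboxylate displaces the alkoxyphosphonium group at C7′ by SN2, should convert the threo (7′R) alcohol into the erythro (7′S) ester, as is known for arylglycerol β-aryl ethers.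

Step 19
Reactants: 28 (1S,2R)-3-(tert-butyldimethylsilyloxy)-2-(4-DHB-2,6-dimethoxyphenoxy)-1-[3-methoxy-4-(triisopropylsilyloxy)phenyl]propyl 4-nitrobenzoate
Product: 29 (1S,2R)-3-(tert-butyldimethylsilyloxy)-2-(4-DHB-2,6-dimethoxyphenoxy)-1-[3-methoxy-4-(triisopropylsilyloxy)phenyl]propan-1-ol
Conditions: K2CO3 (0.3 equiv), MeOH/THF, 0 °C
Reagents that add atoms: none
Why: Base-catalysed methanolysis of the activated 4-nitrobenzoate proceeds by acyl–oxygen cleavage, so C7′ keeps its new configuration, and at 0 °C the aryl TIPS ether should survive.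

Step 20
Reactants: 29 (1S,2R)-3-(tert-butyldimethylsilyloxy)-2-(4-DHB-2,6-dimethoxyphenoxy)-1-[3-methoxy-4-(triisopropylsilyloxy)phenyl]propan-1-ol
Product: 30 (1S,2R)-1,3-bis(tert-butyldimethylsilyloxy)-2-(4-DHB-2,6-dimethoxyphenoxy)-1-[3-methoxy-4-(triisopropylsilyloxy)phenyl]propane
Conditions: TBSOTf, 2,6-lutidine, CH2Cl2, −78 → 0 °C
Reagents that add atoms: tert-butyldimethylsilyl trifluoromethanesulfonate, CC(C)(C)[Si](C)(C)OS(=O)(=O)C(F)(F)F
Why: The silyl triflate with 2,6-lutidine silylates the hindered secondary alcohol and removes the last acidic proton before the organolithium step.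

Step 21
Reactants: 30 (1S,2R)-1,3-bis(tert-butyldimethylsilyloxy)-2-(4-DHB-2,6-dimethoxyphenoxy)-1-[3-methoxy-4-(triisopropylsilyloxy)phenyl]propane
Product: 32 (2R,3S)-2-{4-[(1S,2R)-1,3-bis(tert-butyldimethylsilyloxy)-1-[3-methoxy-4-(triisopropylsilyloxy)phenyl]propan-2-yl]oxy-3,5-dimethoxyphenyl}-3-[(tert-butyldiphenylsilyl)oxymethyl]-7-methoxy-2,3-dihydro-1-benzofuran-5-carbaldehyde, via aryllithium 31 (not isolated)
Conditions: t-BuLi (2.1 equiv), THF, −78 °C; DMF, −78 → 0 °C; H2O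
Reagents that add atoms: N,N-dimethylformamide, CN(C)C=O
Why: Bromine–lithium exchange on the fully silylated aryl bromide followed by formylation of the aryllithium with DMF (Bouveault aldehyde synthesis) installs the C5 aldehyde with no acidic or electrophilic group left to interfere.

Step 22
Reactants: 32 (2R,3S)-2-{4-[(1S,2R)-1,3-bis(tert-butyldimethylsilyloxy)-1-[3-methoxy-4-(triisopropylsilyloxy)phenyl]propan-2-yl]oxy-3,5-dimethoxyphenyl}-3-[(tert-butyldiphenylsilyl)oxymethyl]-7-methoxy-2,3-dihydro-1-benzofuran-5-carbaldehyde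
Product: 33 (2R,3S)-2-{4-[(1S,2R)-1,3-dihydroxy-1-(4-hydroxy-3-methoxyphenyl)propan-2-yl]oxy-3,5-dimethoxyphenyl}-3-(hydroxymethyl)-7-methoxy-2,3-dihydro-1-benzofuran-5-carbaldehyde
Conditions: TBAF/AcOH (1:1, 8 equiv), THF, 0 °C → rt
Reagents that add atoms: none
Why: Fluoride-mediated cleavage of all four silyl ethers, buffered with acetic acid so that the phenol, the aldehyde and the benzylic carbinol are not exposed to strong base, should release the target without touching a stereocenter.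

**Compound list**

1 | 5-bromo-2-hydroxy-3-methoxybenzaldehyde | COc1cc(Br)cc(C=O)c1O | starting material
2 | 4-bromo-2-ethenyl-6-methoxyphenol | COc1cc(Br)cc(C=C)c1O | intermediate
3 | rac-1-(5-bromo-2-hydroxy-3-methoxyphenyl)ethane-1,2-diol | COc1cc(Br)cc(C(O)CO)c1O | intermediate
4 | rac-4-bromo-2-[2-(tert-butyldiphenylsilyloxy)-1-hydroxyethyl]-6-methoxyphenol | COc1cc(Br)cc(C(O)CO[Si](c2ccccc2)(c2ccccc2)C(C)(C)C)c1O | intermediate
5 | rac-4-bromo-2-[2-(tert-butyldiphenylsilyloxy)-1-(4-methylbenzenesulfonyl)ethyl]-6-methoxyphenol | COc1cc(Br)cc(C(CO[Si](c2ccccc2)(c2ccccc2)C(C)(C)C)S(=O)(=O)c2ccc(C)cc2)c1O | intermediate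
6 | syringaldehyde (4-hydroxy-3,5-dimethoxybenzaldehyde) | COc1cc(C=O)cc(OC)c1O | starting material
7 | ethyl 2-(4-formyl-2,6-dimethoxyphenoxy)acetate | CCOC(=O)COc1c(OC)cc(C=O)cc1OC | intermediate
8 | ethyl 2-[4-(hydroxymethyl)-2,6-dimethoxyphenoxy]acetate | CCOC(=O)COc1c(OC)cc(CO)cc1OC | intermediate
9 | ethyl 2-[4-(bromomethyl)-2,6-dimethoxyphenoxy]acetate | CCOC(=O)COc1c(OC)cc(CBr)cc1OC | intermediate
10 | (2S,5S)-hexane-2,5-diol | C[C@H](O)CC[C@H](C)O | starting material
11 | (2S,5S)-hexane-2,5-diyl dimethanesulfonate | C[C@H](OS(C)(=O)=O)CC[C@H](C)OS(C)(=O)=O | intermediate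
12 | (2R,5R)-2,5-dimethylthiolane | C[C@@H]1CC[C@@H](C)S1 | intermediate
13 | (2R,5R)-1-[4-(2-ethoxy-2-oxoethoxy)-3,5-dimethoxybenzyl]-2,5-dimethylthiolan-1-ium tetrafluoroborate | CCOC(=O)COc1c(OC)cc(C[S+]2[C@H](C)CC[C@H]2C)cc1OC.F[B-](F)(F)F | intermediate
14 | benzylide of 13: [(2R,5R)-2,5-dimethylthiolan-1-ium-1-yl][4-(2-ethoxy-2-oxoethoxy)-3,5-dimethoxyphenyl]methanide | CCOC(=O)COc1c(OC)cc([CH-][S+]2[C@H](C)CC[C@H]2C)cc1OC | intermediate
15 | (6E)-4-bromo-6-[2-(tert-butyldiphenylsilyloxy)ethylidene]-2-methoxycyclohexa-2,4-dien-1-one | COC1=CC(Br)=C/C(=C\CO[Si](c2ccccc2)(c2ccccc2)C(C)(C)C)C1=O | intermediate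
16 | 4-bromo-2-{(2S,3S)-1-(tert-butyldiphenylsilyloxy)-3-[(2R,5R)-2,5-dimethylthiolan-1-ium-1-yl]-3-[4-(2-ethoxy-2-oxoethoxy)-3,5-dimethoxyphenyl]propan-2-yl}-6-methoxyphenolate | CCOC(=O)COc1c(OC)cc([C@@H]([S+]2[C@H](C)CC[C@H]2C)[C@H](CO[Si](c3ccccc3)(c3ccccc3)C(C)(C)C)c3cc(Br)cc(OC)c3[O-])cc1OC | intermediate
17 | ethyl 2-{4-[(2R,3S)-5-bromo-3-[(tert-butyldiphenylsilyl)oxymethyl]-7-methoxy-2,3-dihydro-1-benzofuran-2-yl]-2,6-dimethoxyphenoxy}acetate | CCOC(=O)COc1c(OC)cc([C@@H]2Oc3c(OC)cc(Br)cc3[C@H]2CO[Si](c4ccccc4)(c4ccccc4)C(C)(C)C)cc1OC | intermediate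
18 | 2-(4-DHB-2,6-dimethoxyphenoxy)acetic acid | OC(=O)COc1c(OC)cc([C@@H]2Oc3c(OC)cc(Br)cc3[C@H]2CO[Si](c4ccccc4)(c4ccccc4)C(C)(C)C)cc1OC | intermediate
19 | (S)-4-benzyl-1,3-oxazolidin-2-one | O=C1N[C@@H](Cc2ccccc2)CO1 | starting material
20 | 2-(4-DHB-2,6-dimethoxyphenoxy)acetic 2,2-dimethylpropanoic anhydride | CC(C)(C)C(=O)OC(=O)COc1c(OC)cc([C@@H]2Oc3c(OC)cc(Br)cc3[C@H]2CO[Si](c4ccccc4)(c4ccccc4)C(C)(C)C)cc1OC | intermediate
21 | (4S)-4-benzyl-3-[2-(4-DHB-2,6-dimethoxyphenoxy)acetyl]-1,3-oxazolidin-2-one | O=C(COc1c(OC)cc([C@@H]2Oc3c(OC)cc(Br)cc3[C@H]2CO[Si](c4ccccc4)(c4ccccc4)C(C)(C)C)cc1OC)N1C(=O)OC[C@@H]1Cc1ccccc1 | intermediate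
22 | vanillin | COc1cc(C=O)ccc1O | starting material
23 | 3-methoxy-4-(triisopropylsilyloxy)benzaldehyde | COc1cc(C=O)ccc1O[Si](C(C)C)(C(C)C)C(C)C | intermediate
24 | dibutylboron (Z)-enolate of 21 | CCCCB(CCCC)O/C(=C\Oc1c(OC)cc([C@@H]2Oc3c(OC)cc(Br)cc3[C@H]2CO[Si](c4ccccc4)(c4ccccc4)C(C)(C)C)cc1OC)N1C(=O)OC[C@@H]1Cc1ccccc1 | intermediate
25 | (4S)-4-benzyl-3-{(2S,3R)-2-(4-DHB-2,6-dimethoxyphenoxy)-3-hydroxy-3-[3-methoxy-4-(triisopropylsilyloxy)phenyl]propanoyl}-1,3-oxazolidin-2-one | COc1cc([C@@H](O)[C@@H](C(=O)N2C(=O)OC[C@@H]2Cc2ccccc2)Oc2c(OC)cc([C@@H]3Oc4c(OC)cc(Br)cc4[C@H]3CO[Si](c5ccccc5)(c5ccccc5)C(C)(C)C)cc2OC)ccc1O[Si](C(C)C)(C(C)C)C(C)C | intermediate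
26 | (1R,2R)-2-(4-DHB-2,6-dimethoxyphenoxy)-1-[3-methoxy-4-(triisopropylsilyloxy)phenyl]propane-1,3-diol | COc1cc([C@@H](O)[C@@H](CO)Oc2c(OC)cc([C@@H]3Oc4c(OC)cc(Br)cc4[C@H]3CO[Si](c5ccccc5)(c5ccccc5)C(C)(C)C)cc2OC)ccc1O[Si](C(C)C)(C(C)C)C(C)C | intermediate
27 | (1R,2R)-3-(tert-butyldimethylsilyloxy)-2-(4-DHB-2,6-dimethoxyphenoxy)-1-[3-methoxy-4-(triisopropylsilyloxy)phenyl]propan-1-ol | COc1cc([C@@H](O)[C@@H](CO[Si](C)(C)C(C)(C)C)Oc2c(OC)cc([C@@H]3Oc4c(OC)cc(Br)cc4[C@H]3CO[Si](c5ccccc5)(c5ccccc5)C(C)(C)C)cc2OC)ccc1O[Si](C(C)C)(C(C)C)C(C)C | intermediate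
28 | (1S,2R)-3-(tert-butyldimethylsilyloxy)-2-(4-DHB-2,6-dimethoxyphenoxy)-1-[3-methoxy-4-(triisopropylsilyloxy)phenyl]propyl 4-nitrobenzoate | COc1cc([C@H](OC(=O)c2ccc(cc2)[N+](=O)[O-])[C@@H](CO[Si](C)(C)C(C)(C)C)Oc2c(OC)cc([C@@H]3Oc4c(OC)cc(Br)cc4[C@H]3CO[Si](c5ccccc5)(c5ccccc5)C(C)(C)C)cc2OC)ccc1O[Si](C(C)C)(C(C)C)C(C)C | intermediate
29 | (1S,2R)-3-(tert-butyldimethylsilyloxy)-2-(4-DHB-2,6-dimethoxyphenoxy)-1-[3-methoxy-4-(triisopropylsilyloxy)phenyl]propan-1-ol | COc1cc([C@H](O)[C@@H](CO[Si](C)(C)C(C)(C)C)Oc2c(OC)cc([C@@H]3Oc4c(OC)cc(Br)cc4[C@H]3CO[Si](c5ccccc5)(c5ccccc5)C(C)(C)C)cc2OC)ccc1O[Si](C(C)C)(C(C)C)C(C)C | intermediate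
30 | (1S,2R)-1,3-bis(tert-butyldimethylsilyloxy)-2-(4-DHB-2,6-dimethoxyphenoxy)-1-[3-methoxy-4-(triisopropylsilyloxy)phenyl]propane | COc1cc([C@H](O[Si](C)(C)C(C)(C)C)[C@@H](CO[Si](C)(C)C(C)(C)C)Oc2c(OC)cc([C@@H]3Oc4c(OC)cc(Br)cc4[C@H]3CO[Si](c5ccccc5)(c5ccccc5)C(C)(C)C)cc2OC)ccc1O[Si](C(C)C)(C(C)C)C(C)C | intermediate
31 | 5-lithio analogue of 30 (lithium in place of bromine on ring C) | COc1cc([C@H](O[Si](C)(C)C(C)(C)C)[C@@H](CO[Si](C)(C)C(C)(C)C)Oc2c(OC)cc([C@@H]3Oc4c(OC)cc([Li])cc4[C@H]3CO[Si](c5ccccc5)(c5ccccc5)C(C)(C)C)cc2OC)ccc1O[Si](C(C)C)(C(C)C)C(C)C | intermediate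
32 | (2R,3S)-2-{4-[(1S,2R)-1,3-bis(tert-butyldimethylsilyloxy)-1-[3-methoxy-4-(triisopropylsilyloxy)phenyl]propan-2-yl]oxy-3,5-dimethoxyphenyl}-3-[(tert-butyldiphenylsilyl)oxymethyl]-7-methoxy-2,3-dihydro-1-benzofuran-5-carbaldehyde | COc1cc([C@H](O[Si](C)(C)C(C)(C)C)[C@@H](CO[Si](C)(C)C(C)(C)C)Oc2c(OC)cc([C@@H]3Oc4c(OC)cc(C=O)cc4[C@H]3CO[Si](c5ccccc5)(c5ccccc5)C(C)(C)C)cc2OC)ccc1O[Si](C(C)C)(C(C)C)C(C)C | intermediate
33 | (2R,3S)-2-{4-[(1S,2R)-1,3-dihydroxy-1-(4-hydroxy-3-methoxyphenyl)propan-2-yl]oxy-3,5-dimethoxyphenyl}-3-(hydroxymethyl)-7-methoxy-2,3-dihydro-1-benzofuran-5-carbaldehyde | COc1cc([C@H](O)[C@@H](CO)Oc2c(OC)cc([C@@H]3Oc4c(OC)cc(C=O)cc4[C@H]3CO)cc2OC)ccc1O | target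

**Summary**

Total step count: 22.

Longest linear sequence: 15 steps (steps 5, 6, 7, 10, 11, 12, 13, 15–22; the branch from 1 through steps 1–4 and then 11–13 and 15–22 is equally long).

**Steps most likely to fail**

Step 11 (proposed new method). The quinone methide may tautomerise to the vinylphenol before the low steady-state concentration of ylide captures it. The sulfonium salt may transfer its benzyl group to the phenoxide. The benzylide may add with poor facial selectivity, or the betaine may epimerise before closure, eroding ee or the trans ratio.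

Fallback by known chemistry: C3 is set by an auxiliary-controlled aldol reaction and ring D is closed by acid-mediated benzylic etherification. It sets out from 2 (using 7) and returns to the route at 17.
- Vinylphenol 2 is protected as 5-bromo-1-ethenyl-3-methoxy-2-(methoxymethoxy)benzene F1 (MOMCl, iPr2NEt).
- Hydroboration–oxidation (9-BBN; NaOH, H2O2) gives 2-[5-bromo-3-methoxy-2-(methoxymethoxy)phenyl]ethanol F2.
- Oxidation (TEMPO, NaOCl, NaClO2) gives the arylacetic acid F3.
- Acylation of (R)-4-benzyl-2-oxazolidinone (PivCl, Et3N, LiCl) gives the arylacetyl imide F4.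
- An Evans syn aldol reaction (Bu2BOTf, iPr2NEt) with aldehyde 7 gives the aldol adduct F5.
- NaBH4 in THF/H2O at 0 °C removes the auxiliary while leaving the ethyl ester, giving the 1,3-diol F6 with the future C3 in the S configuration.
- TBDPSCl/imidazole silylates the primary hydroxyl to give the silyl ether F7.
- TFA in CH2Cl2 cleaves the MOM ether and ionises the benzylic alcohol next to ring B; the phenol closes ring D to the thermodynamically favoured trans isomer, which is 17.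

Step 4. Ionisation of the benzylic alcohol next to the silyloxymethyl group may be slow. The cation may also lose a proton or rearrange (enol ether or arylacetaldehyde formation) faster than the weakly nucleophilic sulfinic acid captures it.

Fallback: sulfur is introduced as a thiol and oxidised afterwards. It sets out from 4 and returns at 5. ZnI2-catalysed substitution of the benzylic hydroxyl by 4-methylbenzenethiol (ClCH2CH2Cl, rt) gives rac-4-bromo-2-[2-(tert-butyldiphenylsilyloxy)-1-(4-methylphenylsulfanyl)ethyl]-6-methoxyphenol F8, which mCPBA (2.2 equiv, CH2Cl2, 0 °C) oxidises to sulfone 5.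

Step 18. The activated oxyphosphonium ion at the electron-rich benzylic carbon may ionise, so that substitution loses its stereospecificity, or it may eliminate toward the enol ether.

Fallback: inversion by oxidation and chelation-controlled reduction. It sets out from 27 and returns at 29. Dess–Martin periodinane with NaHCO3 in CH2Cl2 gives (2R)-3-(tert-butyldimethylsilyloxy)-2-(4-DHB-2,6-dimethoxyphenoxy)-1-[3-methoxy-4-(triisopropylsilyloxy)phenyl]propan-1-one F9. Zn(BH4)2 in Et2O at −30 °C then delivers hydride to the zinc chelate of the carbonyl and aryl ether oxygens from the face opposite the silyloxymethyl group, which should give the 1,2-anti (1S) alcohol 29.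

**Further compounds**

F1 | step 11 | 5-bromo-1-ethenyl-3-methoxy-2-(methoxymethoxy)benzene | COCOc1c(OC)cc(Br)cc1C=C
F2 | step 11 | 2-[5-bromo-3-methoxy-2-(methoxymethoxy)phenyl]ethan-1-ol | COCOc1c(OC)cc(Br)cc1CCO
F3 | step 11 | 2-[5-bromo-3-methoxy-2-(methoxymethoxy)phenyl]acetic acid | COCOc1c(OC)cc(Br)cc1CC(O)=O
F4 | step 11 | (4R)-4-benzyl-3-{2-[5-bromo-3-methoxy-2-(methoxymethoxy)phenyl]acetyl}-1,3-oxazolidin-2-one | COCOc1c(OC)cc(Br)cc1CC(=O)N1C(=O)OC[C@H]1Cc1ccccc1
F5 | step 11 | ethyl 2-{4-[(1R,2R)-3-[(4R)-4-benzyl-2-oxo-1,3-oxazolidin-3-yl]-2-[5-bromo-3-methoxy-2-(methoxymethoxy)phenyl]-1-hydroxy-3-oxopropyl]-2,6-dimethoxyphenoxy}acetate | COCOc1c(OC)cc(Br)cc1[C@@H](C(=O)N1C(=O)OC[C@H]1Cc1ccccc1)[C@@H](O)c1cc(OC)c(OCC(=O)OCC)c(OC)c1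
F6 | step 11 | ethyl 2-{4-[(1R,2S)-2-[5-bromo-3-methoxy-2-(methoxymethoxy)phenyl]-1,3-dihydroxypropyl]-2,6-dimethoxyphenoxy}acetate | COCOc1c(OC)cc(Br)cc1[C@@H](CO)[C@@H](O)c1cc(OC)c(OCC(=O)OCC)c(OC)c1
F7 | step 11 | ethyl 2-{4-[(1R,2S)-2-[5-bromo-3-methoxy-2-(methoxymethoxy)phenyl]-3-(tert-butyldiphenylsilyloxy)-1-hydroxypropyl]-2,6-dimethoxyphenoxy}acetate | COCOc1c(OC)cc(Br)cc1[C@@H](CO[Si](c2ccccc2)(c2ccccc2)C(C)(C)C)[C@@H](O)c1cc(OC)c(OCC(=O)OCC)c(OC)c1
F8 | step 4 | rac-4-bromo-2-[2-(tert-butyldiphenylsilyloxy)-1-(4-methylphenylsulfanyl)ethyl]-6-methoxyphenol | COc1cc(Br)cc(C(CO[Si](c2ccccc2)(c2ccccc2)C(C)(C)C)Sc2ccc(C)cc2)c1O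
F9 | step 18 | (2R)-3-(tert-butyldimethylsilyloxy)-2-(4-DHB-2,6-dimethoxyphenoxy)-1-[3-methoxy-4-(triisopropylsilyloxy)phenyl]propan-1-one | COc1cc(C(=O)[C@@H](CO[Si](C)(C)C(C)(C)C)Oc2c(OC)cc([C@@H]3Oc4c(OC)cc(Br)cc4[C@H]3CO[Si](c5ccccc5)(c5ccccc5)C(C)(C)C)cc2OC)ccc1O[Si](C(C)C)(C(C)C)C(C)C
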